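## Retrosynthetic overview

1. The palmitate and the N-methyl-2-quinolone are released together at the end: N-methylation of a (2R)-2-isopropenyl-4,8-dimethoxy-2,3-dihydrofuro[2,3-b]quinoline, opening of the quinolinium salt at C-9a by water (the pyridine ring loses its aromaticity, the C–O bond of the stereocentre stays intact), then acylation with palmitoyl chloride in the same flask.
2. The dihydrofuran ring with the only stereocentre comes from an enantioselective Pd-catalysed carbopalladation/allylic etherification of isoprene with 3-iodo-4,8-dimethoxyquinolin-2(1H)-one (C3–CH2 and C–O bonds in one step).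
3. The iodolactam comes from 4-hydroxy-8-methoxyquinolin-2(1H)-one by C-3 iodination and O-4 methylation.
4. The pyridone ring is built on o-anisidine with Meldrum's acid (amide formation, then Friedel–Crafts closure).
5. Ring order: benzene ring (bought) → pyridone ring (step 1) → temporary dihydrofuran ring (step 4) → reopened in step 5.

Assumption: the ligand enantiomer that gives (R)-8 in step 4 is assigned by analogy with the dihydrobenzofuran series and is confirmed in the first run; both ligand enantiomers are accessible.

## Route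

Step 1
Reactants: 1 2-methoxyaniline (o-anisidine); 2 2,2-dimethyl-1,3-dioxane-4,6-dione (Meldrum's acid)
Product: 4 4-hydroxy-8-methoxyquinolin-2(1H)-one, via malonamic acid 3 (not isolated)
Conditions: neat, 90 °C, acetone distilled off; then Eaton's reagent (P2O5 in MeSO3H, as solvent), 70 °C; ice-water
Reagents that add atoms: none
Why: Aminolysis of Meldrum's acid by the aniline gives the malonamic acid, and Eaton's reagent then closes the pyridone ring by intramolecular Friedel–Crafts acylation at the only free position ortho to nitrogen, so the methoxy group ends up at C-8.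

Step 2
Reactants: 4 4-hydroxy-8-methoxyquinolin-2(1H)-one
Product: 5 4-hydroxy-3-iodo-8-methoxyquinolin-2(1H)-one
Conditions: NIS (1.05 equiv), DMF, rt, dark
Reagents that add atoms: N-iodosuccinimide, O=C1CCC(=O)N1I
Why: Electrophilic iodination of an enol goes to C-3 because this carbon between the 4-hydroxy and 2-oxo groups is far more nucleophilic than the anisole ring.

Step 3
Reactants: 5 4-hydroxy-3-iodo-8-methoxyquinolin-2(1H)-one
Product: 6 3-iodo-4,8-dimethoxyquinolin-2(1H)-one
Conditions: TMSCHN2 (1.3 equiv), MeOH/CH2Cl2, 0 °C to rt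
Reagents that add atoms: trimethylsilyldiazomethane, C[Si](C)(C)C=[N+]=[N-]
Why: Diazomethane released in situ methylates only the acidic vinylogous-acid 4-OH (O-alkylation of an enol by a diazoalkane), leaving the much less acidic lactam N–H/C=O free as the nucleophile for step 4.

Step 4
Reactants: 6 3-iodo-4,8-dimethoxyquinolin-2(1H)-one; 7 2-methylbuta-1,3-diene (isoprene)
Product: 8 (2R)-4,8-dimethoxy-2-(prop-1-en-2-yl)-2,3-dihydrofuro[2,3-b]quinoline
Conditions: Pd2(dba)3·CHCl3 (2.5 mol%), chiral sulfinamide monophosphine ligand (TY-Phos type, 10 mol%), Cs2CO3 (2 equiv), 7 (5 equiv), 1,4-dioxane, 70 °C, sealed tube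
Reagents that add atoms: none
Why: Proposed new method: oxidative addition of the carbon–iodine bond to zerovalent palladium, carbopalladation of the unsubstituted vinyl group of isoprene and capture of the resulting 2-methyl-π-allyl palladium complex by the lactam oxygen (the nitrogen cannot reach it) close the dihydrofuran ring in a Larock-type heteroannulation, the chiral ligand fixing C-2 as (R) in the C–O bond-forming allylic substitution; the closest known reaction type is the enantioselective Heck/Tsuji–Trost annulation of 2-halophenols with 1,3-dienes, isoprene included, to 2-isopropenyl-2,3-dihydrobenzofurans.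

Step 5
Reactants: 8 (2R)-4,8-dimethoxy-2-(prop-1-en-2-yl)-2,3-dihydrofuro[2,3-b]quinoline; 9 hexadecanoyl chloride (palmitoyl chloride)
Product: 12 (2R)-1-(4,8-dimethoxy-1-methyl-2-oxo-1,2-dihydroquinolin-3-yl)-3-methylbut-3-en-2-yl hexadecanoate, via quinolinium triflate 10 (not isolated), via alcohol 11 (not isolated)
Conditions: MeOTf (1.3 equiv), CH2Cl2, 0 °C to rt; then H2O (1.2 equiv), i-Pr2NEt (5 equiv), MeCN, rt; then 9 (2 equiv), DMAP (0.2 equiv), rt
Reagents that add atoms: methyl trifluoromethanesulfonate, COS(=O)(=O)C(F)(F)F; water, O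
Why: N-Methylation (Menshutkin-type quaternisation) turns the cyclic lactim ether into a 2-alkoxyquinolinium salt that water attacks at C-9a, as in the base-induced ring opening of O-methyl dihydrofuroquinolinium salts to 3-(2-hydroxyalkyl)-1-methyl-2-quinolones, so the pyridine ring loses its aromaticity, the C-2–O bond is not touched and the (R) centre is kept, and the freed alcohol is esterified in the same flask by DMAP-catalysed acylation.

## Compound list

1 | 2-methoxyaniline (o-anisidine) | COc1ccccc1N | starting material
2 | 2,2-dimethyl-1,3-dioxane-4,6-dione (Meldrum's acid) | CC1(C)OC(=O)CC(=O)O1 | starting material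
3 | 3-[(2-methoxyphenyl)amino]-3-oxopropanoic acid (malonamic acid, not isolated) | COc1ccccc1NC(=O)CC(=O)O | intermediate
4 | 4-hydroxy-8-methoxyquinolin-2(1H)-one | COc1cccc2c(O)cc(=O)[nH]c12 | intermediate
5 | 4-hydroxy-3-iodo-8-methoxyquinolin-2(1H)-one | COc1cccc2c(O)c(I)c(=O)[nH]c12 | intermediate
6 | 3-iodo-4,8-dimethoxyquinolin-2(1H)-one | COc1cccc2c(OC)c(I)c(=O)[nH]c12 | intermediate
7 | 2-methylbuta-1,3-diene (isoprene) | C=CC(C)=C | starting material
8 | (2R)-4,8-dimethoxy-2-(prop-1-en-2-yl)-2,3-dihydrofuro[2,3-b]quinoline | C=C(C)[C@H]1Cc2c(OC)c3cccc(OC)c3nc2O1 | intermediate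
9 | hexadecanoyl chloride (palmitoyl chloride) | CCCCCCCCCCCCCCCC(=O)Cl | starting material
10 | (2R)-4,8-dimethoxy-9-methyl-2-(prop-1-en-2-yl)-2,3-dihydrofuro[2,3-b]quinolin-9-ium trifluoromethanesulfonate (not isolated) | C=C(C)[C@H]1Cc2c(OC)c3cccc(OC)c3[n+](C)c2O1.[O-]S(=O)(=O)C(F)(F)F | intermediate
11 | 3-[(2R)-2-hydroxy-3-methylbut-3-en-1-yl]-4,8-dimethoxy-1-methylquinolin-2(1H)-one (not isolated) | C=C(C)[C@@H](Cc1c(OC)c2cccc(OC)c2n(C)c1=O)O | intermediate
12 | (2R)-1-(4,8-dimethoxy-1-methyl-2-oxo-1,2-dihydroquinolin-3-yl)-3-methylbut-3-en-2-yl hexadecanoate (CNP0203784.1) | C=C(C)[C@@H](Cc1c(OC)c2cccc(OC)c2n(C)c1=O)OC(=O)CCCCCCCCCCCCCCC | target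

## Step count and fallbacks

Total step count: 5. Longest linear sequence: 5 (1 → 4 → 5 → 6 → 8 → 12).

Steps most likely to fail, in this order: step 4, step 5, step 3.

**Step 4** (new substrate class for the asymmetric annulation; enantioselectivity and the isopropenyl versus 2-methyl-2-vinyl regiochemistry are unproven). The fallback sets out from 6 and comes back at 8. It replaces the palladium allyl chemistry by an epoxide route. Stille coupling of 6 with tributyl(3-methylbut-2-en-1-yl)stannane (Pd(PPh3)4, DMF, 90 °C) gives 4,8-dimethoxy-3-(3-methylbut-2-en-1-yl)quinolin-2(1H)-one F1. Asymmetric epoxidation with KHSO5 (used as 2 KHSO5·KHSO4·K2SO4) and the enantiomer of the fructose-derived Shi ketone gives 3-{[(2S)-3,3-dimethyloxiran-2-yl]methyl}-4,8-dimethoxyquinolin-2(1H)-one F2. With K2CO3 in MeOH the lactam oxygen attacks the secondary epoxide carbon (5-exo, inversion) to give 2-[(2R)-4,8-dimethoxy-2,3-dihydrofuro[2,3-b]quinolin-2-yl]propan-2-ol F3. Dehydration of the tertiary alcohol with Burgess reagent (toluene, 60 °C) then gives 8.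

**Step 5** (quaternisation at a nitrogen flanked by the 8-methoxy group; possible attack at C-4 or elimination instead of addition at C-9a; acylation in the presence of the hydrolysis reagents). Isolating 11 before acylation is the first remedy but changes only the conditions. The fallback that changes the approach sets out from 6 and comes back at 12. It uses the other reactivity mode of the quinolinium salt, substitution at the alkyl carbon as in the Mukaiyama inversion of 2-alkoxy-1-methylpyridinium salts. Step 4 is run on 6 with the antipodal ligand to give (2S)-4,8-dimethoxy-2-(prop-1-en-2-yl)-2,3-dihydrofuro[2,3-b]quinoline F4. Methyl triflate converts it into (2S)-4,8-dimethoxy-9-methyl-2-(prop-1-en-2-yl)-2,3-dihydrofuro[2,3-b]quinolin-9-ium trifluoromethanesulfonate F5. Tetrabutylammonium hexadecanoate (MeCN, 50 °C) opens the ring by SN2 at C-2 with inversion and gives 12 directly. The weak point of this fallback is that attack of the carboxylate on the 4-O-methyl group probably competes and may dominate, so the product ratio has to be checked.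

**Step 3** (O-4 versus O-2 or N methylation of the ambident hydroxyquinolone). The fallback sets out from 5 and comes back at 6. It sets the oxygen pattern by substitution instead of alkylation. POCl3 (100 °C) converts 5 into 2,4-dichloro-3-iodo-8-methoxyquinoline F6. NaOMe in MeOH at reflux gives 3-iodo-2,4,8-trimethoxyquinoline F7. 6 M HCl in dioxane (60 °C) hydrolyses only the lactim (2-) ether and returns 6.

Further compounds

F1 | step 4 | 4,8-dimethoxy-3-(3-methylbut-2-en-1-yl)quinolin-2(1H)-one | CC(C)=CCc1c(OC)c2cccc(OC)c2[nH]c1=O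
F2 | step 4 | 3-{[(2S)-3,3-dimethyloxiran-2-yl]methyl}-4,8-dimethoxyquinolin-2(1H)-one | CC1(C)O[C@H]1Cc1c(OC)c2cccc(OC)c2[nH]c1=O
F3 | step 4 | 2-[(2R)-4,8-dimethoxy-2,3-dihydrofuro[2,3-b]quinolin-2-yl]propan-2-ol | CC(C)(O)[C@H]1Cc2c(OC)c3cccc(OC)c3nc2O1
F4 | step 5 | (2S)-4,8-dimethoxy-2-(prop-1-en-2-yl)-2,3-dihydrofuro[2,3-b]quinoline | C=C(C)[C@@H]1Cc2c(OC)c3cccc(OC)c3nc2O1
F5 | step 5 | (2S)-4,8-dimethoxy-9-methyl-2-(prop-1-en-2-yl)-2,3-dihydrofuro[2,3-b]quinolin-9-ium trifluoromethanesulfonate | C=C(C)[C@@H]1Cc2c(OC)c3cccc(OC)c3[n+](C)c2O1.[O-]S(=O)(=O)C(F)(F)F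
F6 | step 3 | 2,4-dichloro-3-iodo-8-methoxyquinoline | COc1cccc2c(Cl)c(I)c(Cl)nc12
F7 | step 3 | 3-iodo-2,4,8-trimethoxyquinoline | COc1cccc2c(OC)c(I)c(OC)nc12
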